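Late in both flasks, the question is which way the single product leaves.

- teal: substrate 0.17 M; reagent 0.260 M; time 30 h
- ochre: substrate 0.17 M; reagent 0.510 M; time 30 h

    substrate + reagent → single product + by-product (k1 = 7.75 L mol⁻¹ h⁻¹)
    reagent + single product → bis adduct + by-product (k2 = 2.93 L mol⁻¹ h⁻¹)
    single product → side product (k3 = 0.184 h⁻¹)

* which of the two there is more of at the end, teal (side product / bis adduct)
* which of the two there is more of at the end, ochre (side product / bis adduct)
* amount of bis adduct at the end, in percent of the substrate charged, teal
* amount of bis adduct at the end, in percent of the substrate charged, ochre

I build the flask up one step at a time. The first step has a half-life of 0.34 h in teal, shorter than the 0.91 h of the second and the 3.8 h of the last, so I reckon it as finished first. That turns the substrate into single product mole for mole and leaves free reagent of 0.0900 M in teal and 0.340 M in ochre, with no bis adduct yet.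

Adding the second step, each bis adduct takes one free reagent. In this reckoning, with the first step taken as finished, teal's free reagent covers 52.9% of the substrate charged, while ochre's, more than the single product, covers 100%.

Adding the last step opens a second exit. At free reagent level B, the second step is pseudo-first-order in single product, and the share going to bis adduct is B/(B + C). Here C is the crossover level, the free reagent at which single product leaves equally by both exits: 0.184 h⁻¹ over 2.93 L mol⁻¹ h⁻¹, or 0.0628 M. The share has the shape of a binding curve with C at its midpoint.

Following the reagent down, the side product made is C times the natural log of free reagent at the start over free reagent at the end, and reagent used plus side product must equal the substrate charged. Solving by repeated substitution, teal ends with 0.0185 M of reagent, below C, and 42.0% bis adduct, so side product leads. Ochre makes 0.0322 M of side product and 81.1% bis adduct.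

The forecast says side product for teal at 45% bis adduct, above my figure, and bis adduct for ochre at 81%, on the ground that in ochre “the second addition outruns that loss by several-fold”.

The simulation gives side product for teal, with 46.8% bis adduct against 52.6% side product, and bis adduct for ochre, with 81.8% bis adduct. Teal stands 4.8 percentage points above my reckoning. At 30 h, teal holds 0.0110 M of reagent, below C, and ochre holds 0.201 M, above it. A neighbour of ochre charged with 1.3 M of reagent starts with 1.13 M free, far above C, and the same balance gives 5.63% side product. That flask ends with 94.5% bis adduct and 5.55% side product.

The numbers of this flask are those of an exercise.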